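## Retrosynthetic overview

1. Both carbon skeletons are bought ready-made, as the two naphthalene-type pentaketide units that the biosynthesis joins: 5-methoxy-1-tetralone 1 (tetralin half) and 8-methoxynaphthalen-1-ol 2 (naphthol half).
2. Functional-group changes on 1: C4–H to C4–OH (bromide 3, hydroxy ketone 4), then C1=O to the (1S)-carbinol (diol 5, both C4 epimers are used).
3. Key disconnection (last step): the C4–C2′ bond, made by cationic alkylation of C2 of 2 with unprotected 5; water is the only leaving group.
4. Ring order: no carbocycle is built. The only ring formed is the transient 1,4-oxygen bridge of 6 (C1–OH onto the C4 cation), opened at once by 2 with inversion to give the trans (1S,4R) pattern of target 7.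

Assumption: the presumed biosynthesis is taken to be attack of C2 of 8-methoxynaphthalen-1-ol on the benzylic carbon peri to the methoxy group of an isosclerone-type 1,4-dioxygenated tetralin unit, and 8-methoxynaphthalen-1-ol is taken as a catalogue compound.

## Route

Step 1
Reactants: 1 5-methoxy-3,4-dihydronaphthalen-1(2H)-one (5-methoxy-1-tetralone)
Product: 4 rac-4-hydroxy-5-methoxy-3,4-dihydronaphthalen-1(2H)-one, via benzylic bromide 3 (not isolated)
Conditions: NBS (1.05 equiv), AIBN (5 mol%), PhCF3, 80 °C, hν; filter; then Ag2CO3 (0.6 equiv), acetone/H2O (4:1), rt, dark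
Reagents that add atoms: N-bromosuccinimide, O=C1CCC(=O)N1Br (bromine of 3); water, O (hydroxyl oxygen of 4)
Why: Wohl–Ziegler radical bromination takes the C4 hydrogen (benzylic radical stabilised by the ortho methoxy group, the C2 hydrogens next to the carbonyl are not abstracted under radical conditions), and silver-assisted SN1 hydrolysis under neutral conditions exchanges bromide for hydroxyl before HBr can be lost to a naphthol; the new C4 stereocenter is left racemic because it is erased in step 3.

Step 2
Reactants: 4 rac-4-hydroxy-5-methoxy-3,4-dihydronaphthalen-1(2H)-one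
Product: 5 (1S,4RS)-5-methoxy-1,2,3,4-tetrahydronaphthalene-1,4-diol (C1 uniformly S, about 1:1 cis and trans epimers at C4)
Conditions: RuCl(p-cymene)[(S,S)-TsDPEN] (1 mol%), HCO2Na (5 equiv), H2O/MeOH (1:1), 40 °C
Reagents that add atoms: none
Why: Noyori–Ikariya asymmetric transfer hydrogenation, in which the (S,S) catalyst delivers hydride to the same ketone face as in 1-tetralone, so C1 is set as S by catalyst control in both enantiomers of 4, while the near-neutral formate medium leaves the acid-labile C4 carbinol untouched and unresolved.

Step 3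
Reactants: 5 (1S,4RS)-5-methoxy-1,2,3,4-tetrahydronaphthalene-1,4-diol; 2 8-methoxynaphthalen-1-ol (3 equiv, excess recovered)
Product: 7 (1S,4R)-4-(1-hydroxy-8-methoxynaphthalen-2-yl)-5-methoxy-1,2,3,4-tetrahydronaphthalen-1-ol, via oxa-bridged ether 6 (not isolated)
Conditions: (PhO)2P(O)OH (10 mol%), HFIP/CH2Cl2 (1:4), 0 °C to rt
Reagents that add atoms: none
Why: Proposed new method: a stereoconvergent dehydrative Friedel–Crafts alkylation in which both C4 epimers of 5 ionise only at C4 (cation stabilised by the ortho methoxy group, whereas C1 is meta to it and stays intact), the C1 hydroxyl closes onto the cation to give the protonated oxygen bridge of 6, and C2 of 2, the carbon ortho to the OH that hydrogen-bonds to the phosphate counter-ion, opens the bridge at C4 from the face opposite to oxygen (inversion, reinforced by the usual anti approach to a remote substituent of a tetralinyl cation), which sets C4 as R, trans to the C1 hydroxyl, with one molecule of water lost from 5; the closest known reaction types are Brønsted-acid or HFIP-promoted dehydrative Friedel–Crafts benzylation of phenols and acid-mediated SN1 opening of 1,4-epoxytetralins.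

## Compound list

1 | 5-methoxy-3,4-dihydronaphthalen-1(2H)-one | COc1cccc2c1CCCC2=O | starting material
2 | 8-methoxynaphthalen-1-ol | COc1cccc2cccc(O)c12 | starting material
3 | rac-4-bromo-5-methoxy-3,4-dihydronaphthalen-1(2H)-one | COc1cccc2c1C(Br)CCC2=O | intermediate
4 | rac-4-hydroxy-5-methoxy-3,4-dihydronaphthalen-1(2H)-one | COc1cccc2c1C(O)CCC2=O | intermediate
5 | (1S,4RS)-5-methoxy-1,2,3,4-tetrahydronaphthalene-1,4-diol (C4 epimer mixture) | COc1cccc2c1C(O)CC[C@@H]2O | intermediate
6 | (1S,4R)-5-methoxy-1,2,3,4-tetrahydro-1,4-epoxynaphthalene | COc1cccc2c1[C@H]3CC[C@@H]2O3 | intermediate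
7 | (1S,4R)-4-(1-hydroxy-8-methoxynaphthalen-2-yl)-5-methoxy-1,2,3,4-tetrahydronaphthalen-1-ol | COc1cccc2c1[C@@H](c1ccc3cccc(OC)c3c1O)CC[C@@H]2O | target

## Step count and risks

Total step count: 3. Longest linear sequence: 3 steps (1 to 4 to 5 to 7); 2 enters in step 3. The enantiomeric purity of 7 equals that of C1 in 5, because C1 is never touched after step 2.

Steps most likely to fail, in order of risk:

**Step 3.** The most likely failure is attack through the para carbon (C4) of 2 instead of C2. Lesser risks are a poor trans/cis ratio, double alkylation of 2, and loss of a second molecule of water from the tetralin to give a naphthalene. The fallback sets out from 2 and 5 and comes back at 7. The para position of 2 is blocked first: NBS in MeCN at −20 °C brominates para to the hydroxyl and gives 4-bromo-8-methoxynaphthalen-1-ol F1. F1 and 5 are then joined under the conditions of step 3; C4 of F1 is blocked and C2 is the open position next to the hydroxyl, so the product is (1S,4R)-4-(4-bromo-1-hydroxy-8-methoxynaphthalen-2-yl)-5-methoxy-1,2,3,4-tetrahydronaphthalen-1-ol F2. Hydrogenolysis of the aryl bromide (H2, Pd/C, NaOAc, MeOH, rt) returns 7; the unactivated C1 carbinol survives these buffered conditions.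

**Step 1.** Possible failures are ring or α-keto bromination, or loss of HBr from 3 to give 5-methoxy-1-naphthol. The fallback sets out from 1 and comes back at 5, replacing steps 1 and 2: the carbinol is set first and C4 is oxygenated afterwards by C–H oxidation. Asymmetric transfer hydrogenation of 1 under the conditions of step 2 gives (S)-5-methoxy-1,2,3,4-tetrahydronaphthalen-1-ol F3. Ac2O, pyridine and DMAP give (S)-5-methoxy-1,2,3,4-tetrahydronaphthalen-1-yl acetate F4. Benzylic oxidation of the C4 methylene (CrO3, AcOH/Ac2O, 10 °C; the acetoxy-bearing C1–H is deactivated) gives (1S)-5-methoxy-4-oxo-1,2,3,4-tetrahydronaphthalen-1-yl acetate F5. LiAlH4 in THF at 0 °C reduces the ketone and cleaves the acetate, giving 5 as its C4 epimer mixture.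

**Step 2.** Possible failures are loss of rate or selectivity caused by the remote C4 hydroxyl, or loss of water from 4. The fallback sets out from 4 (with 2) and comes back at 7: the order of C–C bond formation and reduction is exchanged, and C1 is set on the coupled ketone. 4 and 2 (3 equiv) with TfOH (5 mol%) in HFIP at rt give rac-4-(1-hydroxy-8-methoxynaphthalen-2-yl)-5-methoxy-3,4-dihydronaphthalen-1(2H)-one F6. Catalyst-controlled reduction with (R)-Me-CBS oxazaborolidine (20 mol%) and BH3·SMe2 (2.2 equiv) in THF at −20 °C turns both enantiomers of F6 into (1S) alcohols. These are 7 and its cis isomer (1S,4S)-4-(1-hydroxy-8-methoxynaphthalen-2-yl)-5-methoxy-1,2,3,4-tetrahydronaphthalen-1-ol F7, separated by chromatography; at most half of the material ends as 7.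

## Further compounds

F1 | step 3 | 4-bromo-8-methoxynaphthalen-1-ol | COc1cccc2c(Br)ccc(O)c12
F2 | step 3 | (1S,4R)-4-(4-bromo-1-hydroxy-8-methoxynaphthalen-2-yl)-5-methoxy-1,2,3,4-tetrahydronaphthalen-1-ol | COc1cccc2c1[C@@H](c1cc(Br)c3cccc(OC)c3c1O)CC[C@@H]2O
F3 | step 1 | (S)-5-methoxy-1,2,3,4-tetrahydronaphthalen-1-ol | COc1cccc2c1CCC[C@@H]2O
F4 | step 1 | (S)-5-methoxy-1,2,3,4-tetrahydronaphthalen-1-yl acetate | COc1cccc2c1CCC[C@@H]2OC(C)=O
F5 | step 1 | (1S)-5-methoxy-4-oxo-1,2,3,4-tetrahydronaphthalen-1-yl acetate | COc1cccc2c1C(=O)CC[C@@H]2OC(C)=O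
F6 | step 2 | rac-4-(1-hydroxy-8-methoxynaphthalen-2-yl)-5-methoxy-3,4-dihydronaphthalen-1(2H)-one | COc1cccc2c1C(c1ccc3cccc(OC)c3c1O)CCC2=O
F7 | step 2 | (1S,4S)-4-(1-hydroxy-8-methoxynaphthalen-2-yl)-5-methoxy-1,2,3,4-tetrahydronaphthalen-1-ol | COc1cccc2c1[C@H](c1ccc3cccc(OC)c3c1O)CC[C@@H]2O
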